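The plan rests on opening ring B at its C1–C6 bond. Ring B is a 6-methyl-2,4-dioxygenated benzoate whose carboxyl carbon is esterified to O4 of ring A. Its six ring carbons therefore equal C2–C7 of a 3,5,7-trioxooctanoyl chain, with C8 as the ring methyl. In one operation, aldol attack of C2 on the C7 ketone, loss of water and enolisation create aromatic ring B. The hindered A–B depside bond is then already in place, and O2 and O4 are differentiated by chelation. The precursor is the O4-(3,5,7-trioxooctanoyl) ester of methyl orsellinate, made by phenol capture of a dioxinone-derived acylketene. Ring C and both methyl ethers are added afterwards.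

Key step: step 4

Remarks
- Ring A is the methyl benzoate ring, ring B the central ring and ring C the terminal dihydroxy ring; ring positions count from the carbon bearing the carbonyl group (C1), chain positions from the ester carbonyl (C1) to the terminal methyl (C8).
- Ring A keeps O2 as a free, hydrogen-bonded phenol through the key step and is methylated together with ring B in step 8; this spectator change leaves the skeletons of the key-step precursor and product, the bond formed and the ring closed untouched, lets commercial methyl orsellinate serve as the ketene trap in excess, and removes a protect–methylate–deprotect sequence.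
- All 1,3-dicarbonyl compounds are written as keto tautomers; enolates, phenoxides and carboxylates made by the stated bases count as ionised forms of the numbered compounds.
- The target has no stereocentre and no stereogenic double bond, so no SMILES carries stereo descriptors; the only sp3 centres created are transient ones in the cyclic aldol.

Step 1
Reactants: 1 2,2,6-trimethyl-4H-1,3-dioxin-4-one; 2 acetyl chloride
Product: 3 2,2-dimethyl-6-(2-oxopropyl)-4H-1,3-dioxin-4-one
Conditions: 1 (2 equiv), LiN(SiMe3)2 (2 equiv), THF, −78 °C; 2 (1 equiv), −78 → −20 °C; 1 M HCl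
Reagents that add atoms: none
Why: Vinylogous Claisen-type C-acylation, in which kinetic deprotonation of the C6 methyl group gives the extended lithium dienolate, the acid chloride acylates its γ-carbon, and the second equivalent of dienolate takes up the more acidic proton of 3 so that double acylation is held back.

Step 2
Reactants: 3 2,2-dimethyl-6-(2-oxopropyl)-4H-1,3-dioxin-4-one; 4 N-methoxy-N-methylacetamide
Product: 5 6-(2,4-dioxopentyl)-2,2-dimethyl-4H-1,3-dioxin-4-one
Conditions: LiN(iPr)2 (2.2 equiv), THF, −78 → −40 °C; 4 (1.1 equiv), −78 → −20 °C; cold 1 M HCl to pH 3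
Reagents that add atoms: none
Why: Dianion Claisen condensation, in which the first equivalent of base removes the doubly activated CH2 proton, the second removes a terminal CH3 proton, and the more reactive terminal carbanion takes one acetyl group from the N-methoxy-N-methyl amide, which unlike an acid chloride neither O-acylates nor over-acylates.

Step 3
Reactants: 5 6-(2,4-dioxopentyl)-2,2-dimethyl-4H-1,3-dioxin-4-one; 6 methyl orsellinate (methyl 2,4-dihydroxy-6-methylbenzoate)
Product: 8 3-hydroxy-4-(methoxycarbonyl)-5-methylphenyl 3,5,7-trioxooctanoate, via acylketene 7 (not isolated)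
Conditions: 6 (3 equiv), toluene, 110 °C, 5 added slowly, short hold; evaporate; crude 8 carried on together with the surplus 6
Reagents that add atoms: none
Why: Thermal retro-hetero-Diels–Alder cleavage of the dioxinone expels acetone and the acylketene adds the phenolic O–H (ketene acylation, known for phenols with simple dioxinones); only O4–H of 6 is available because O2–H is hydrogen-bonded to and flanked by the ester, and the excess of phenol outruns capture of the ketene by its own C5 enol oxygen.

Step 4
Reactants: 8 3-hydroxy-4-(methoxycarbonyl)-5-methylphenyl 3,5,7-trioxooctanoate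
Product: 10 methyl lecanorate (methyl 4-[(2,4-dihydroxy-6-methylbenzoyl)oxy]-2-hydroxy-6-methylbenzoate), via cyclic aldol 9 (not isolated)
Conditions: Et3N (2 equiv), CH2Cl2, 0 °C; then CF3CO2H, 0 °C → rt; surplus 6 recovered on chromatography
Reagents that add atoms: none
Why: Et3N ionises 8, the enolates at C2, C4 and C6 interconvert by proton transfer, and the C2 enolate adds to the terminal C7 methyl ketone, which forms the ring B C1–C6 bond and gives the cyclic aldol 9. Loss of water from 9 (E1cB, completed by CF3CO2H) and tautomerisation of the C3 and C5 carbonyl groups to the ring B O2 and O4 phenols make the sequence irreversible; the closest known reaction type is the biomimetic aldol aromatisation of dioxinone-derived 3,5,7-triketo esters to resorcylates. The one new ring, a six-membered carbocycle, closes 6-exo-trig at C7=O, 6-(enolendo) when the enolate is written C2=C3–O and 6-(enolexo) when it is written through the ester carbonyl C1, and both modes are allowed for a six-membered ring. The two sp3 centres of 9 form without control and vanish on aromatisation, so no stereocentre has to be set. The step needs C2-to-C7 carbon–carbon bond formation to beat every transfer of the C1 acyl group away from the ring A oxygen (lactonisation by the C5 enol oxygen, Claisen closure from C6, E1cB loss of the aryloxide). In favour of the aldol path, C7 is an unhindered methyl ketone and a better electrophile than C1, which is deactivated whenever the C2–C3 unit is enolised or ionised; the weak amine in cold CH2Cl2 stops at the monoanion and offers no external nucleophile; aromatisation drains the reversible aldol equilibrium; and the surplus 6 left in the flask returns any released ketene 7 to 8.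

Step 5
Reactants: 6 methyl orsellinate
Product: 11 methyl 2,4-bis(benzyloxy)-6-methylbenzoate
Conditions: BnBr (2.5 equiv), K2CO3 (3 equiv), DMF, 60 °C
Reagents that add atoms: benzyl bromide, BrCc1ccccc1
Why: Williamson ether synthesis, in which excess bromide in warm DMF alkylates the hydrogen-bonded 2-hydroxyl as well as the free 4-hydroxyl.

Step 6
Reactants: 11 methyl 2,4-bis(benzyloxy)-6-methylbenzoate
Product: 12 2,4-bis(benzyloxy)-6-methylbenzoic acid
Conditions: KOH (10 equiv), DMSO–H2O (4:1), 100 °C; then 2 M HCl
Reagents that add atoms: potassium hydroxide, [K+].[OH-]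
Why: Saponification of a di-ortho-substituted methyl benzoate, which needs poorly solvated hydroxide in hot aqueous DMSO and leaves the benzyl aryl ethers untouched.

Step 7
Reactants: 10 methyl lecanorate; 12 2,4-bis(benzyloxy)-6-methylbenzoic acid
Product: 14 methyl 4-[(4-{[2,4-bis(benzyloxy)-6-methylbenzoyl]oxy}-2-hydroxy-6-methylbenzoyl)oxy]-2-hydroxy-6-methylbenzoate, via mixed anhydride 13 (not isolated)
Conditions: 12 (1.1 equiv), (CF3CO)2O (4 equiv), toluene, 0 °C → rt
Reagents that add atoms: none
Why: Mixed-anhydride esterification, the standard depside coupling, in which the hindered electron-rich acid is activated as 13 and acylates the only hydroxyl of 10 that is not hydrogen-bonded to a carbonyl, ring B O4–H, while both chelated 2-hydroxyls and the existing depside bond stay untouched at room temperature.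

Step 8
Reactants: 14 methyl 4-[(4-{[2,4-bis(benzyloxy)-6-methylbenzoyl]oxy}-2-hydroxy-6-methylbenzoyl)oxy]-2-hydroxy-6-methylbenzoate
Product: 15 methyl 4-[(4-{[2,4-bis(benzyloxy)-6-methylbenzoyl]oxy}-2-methoxy-6-methylbenzoyl)oxy]-2-methoxy-6-methylbenzoate
Conditions: MeI (10 equiv), K2CO3 (4 equiv), dry acetone, reflux
Reagents that add atoms: methyl iodide, CI
Why: Double Williamson methylation of the two chelated phenols, the only acidic sites left, in which the large excess of methyl iodide traps each phenoxide quickly and all three ester carbonyls are shielded by two ortho substituents in a medium free of alkoxide.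

Step 9
Reactants: 15 methyl 4-[(4-{[2,4-bis(benzyloxy)-6-methylbenzoyl]oxy}-2-methoxy-6-methylbenzoyl)oxy]-2-methoxy-6-methylbenzoate
Product: 16 methyl 4-[(4-{[2,4-dihydroxy-6-methylbenzoyl]oxy}-2-methoxy-6-methylbenzoyl)oxy]-2-methoxy-6-methylbenzoate (CNP0514431.0)
Conditions: H2 (1 atm), Pd/C (10% Pd on carbon), EtOAc, rt
Reagents that add atoms: none
Why: Catalytic hydrogenolysis of the two benzyl aryl ethers under neutral conditions, which spares the aryl esters, the methyl ester and the methyl ethers and should deliver the stereocentre-free target.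

Compound list
1 | 2,2,6-trimethyl-4H-1,3-dioxin-4-one | CC1=CC(=O)OC(C)(C)O1 | starting material
2 | acetyl chloride | CC(Cl)=O | starting material
3 | 2,2-dimethyl-6-(2-oxopropyl)-4H-1,3-dioxin-4-one | CC(=O)CC1=CC(=O)OC(C)(C)O1 | intermediate
4 | N-methoxy-N-methylacetamide | CON(C)C(C)=O | starting material
5 | 6-(2,4-dioxopentyl)-2,2-dimethyl-4H-1,3-dioxin-4-one | CC(=O)CC(=O)CC1=CC(=O)OC(C)(C)O1 | intermediate
6 | methyl orsellinate (methyl 2,4-dihydroxy-6-methylbenzoate) | COC(=O)c1c(C)cc(O)cc1O | starting material
7 | 3,5,7-trioxooct-1-en-1-one (acylketene) | CC(=O)CC(=O)CC(=O)C=C=O | intermediate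
8 | 3-hydroxy-4-(methoxycarbonyl)-5-methylphenyl 3,5,7-trioxooctanoate | CC(=O)CC(=O)CC(=O)CC(=O)Oc1cc(C)c(C(=O)OC)c(O)c1 | intermediate
9 | 3-hydroxy-4-(methoxycarbonyl)-5-methylphenyl 2-hydroxy-2-methyl-4,6-dioxocyclohexane-1-carboxylate (cyclic aldol, mixture of stereoisomers) | CC1(O)CC(=O)CC(=O)C1C(=O)Oc1cc(C)c(C(=O)OC)c(O)c1 | intermediate
10 | methyl lecanorate (methyl 4-[(2,4-dihydroxy-6-methylbenzoyl)oxy]-2-hydroxy-6-methylbenzoate) | COC(=O)c1c(C)cc(OC(=O)c2c(C)cc(O)cc2O)cc1O | intermediate
11 | methyl 2,4-bis(benzyloxy)-6-methylbenzoate | COC(=O)c1c(C)cc(OCc2ccccc2)cc1OCc1ccccc1 | intermediate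
12 | 2,4-bis(benzyloxy)-6-methylbenzoic acid | OC(=O)c1c(C)cc(OCc2ccccc2)cc1OCc1ccccc1 | intermediate
13 | 2,4-bis(benzyloxy)-6-methylbenzoic trifluoroacetic anhydride | O=C(OC(=O)C(F)(F)F)c1c(C)cc(OCc2ccccc2)cc1OCc1ccccc1 | intermediate
14 | methyl 4-[(4-{[2,4-bis(benzyloxy)-6-methylbenzoyl]oxy}-2-hydroxy-6-methylbenzoyl)oxy]-2-hydroxy-6-methylbenzoate | COC(=O)c1c(C)cc(OC(=O)c2c(C)cc(OC(=O)c3c(C)cc(OCc4ccccc4)cc3OCc3ccccc3)cc2O)cc1O | intermediate
15 | methyl 4-[(4-{[2,4-bis(benzyloxy)-6-methylbenzoyl]oxy}-2-methoxy-6-methylbenzoyl)oxy]-2-methoxy-6-methylbenzoate | COC(=O)c1c(C)cc(OC(=O)c2c(C)cc(OC(=O)c3c(C)cc(OCc4ccccc4)cc3OCc3ccccc3)cc2OC)cc1OC | intermediate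
16 | methyl 4-[(4-{[2,4-dihydroxy-6-methylbenzoyl]oxy}-2-methoxy-6-methylbenzoyl)oxy]-2-methoxy-6-methylbenzoate (CNP0514431.0) | COC(=O)c1c(C)cc(OC(=O)c2c(C)cc(OC(=O)c3c(C)cc(O)cc3O)cc2OC)cc1OC | target

Total step count: 9
Longest linear sequence: 7 steps (1, 2, 3, 4, 7, 8, 9)

Steps most likely to fail

Step 4. Transfer of the C1 acyl group may outrun carbon–carbon bond formation. The ring A aryloxide would then be lost by lactonisation through the C5 enol oxygen, by Claisen closure from C6, or by E1cB fragmentation. The fallback sets out from 6 and 12 and brings ring B in preformed. The acid and the phenol are joined by the mixed-anhydride method of step 7 ((CF3CO)2O, toluene, rt, via 13), which should acylate only the unchelated O4–H and give methyl 4-{[2,4-bis(benzyloxy)-6-methylbenzoyl]oxy}-2-hydroxy-6-methylbenzoate F1. Hydrogenolysis (H2, Pd/C, EtOAc) removes both benzyl groups and comes back to the route at 10.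

Step 3. The ketene may be consumed by its own C5 enol oxygen. The capture may reverse on prolonged heating, or site selectivity between the two hydroxyls of the trap may erode. The fallback sets out from 5 and swaps the order of ring formation and ester formation.
- Et3N in CH2Cl2 at rt closes the same C2–C7 aldol while C1 is still locked in the dioxinone, giving 7-hydroxy-2,2,5-trimethyl-4H-1,3-benzodioxin-4-one F2.
- Williamson benzylation (BnBr, K2CO3, acetone) gives 7-(benzyloxy)-2,2,5-trimethyl-4H-1,3-benzodioxin-4-one F3.
- The monosodium aryloxide of 6 (NaH, 1 equiv, DMF, rt to 50 °C) opens the ring carbonyl of F3 with loss of acetone, a known way to depside bonds. It should give methyl 4-{[4-(benzyloxy)-2-hydroxy-6-methylbenzoyl]oxy}-2-hydroxy-6-methylbenzoate F4.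
- Hydrogenolysis (H2, Pd/C, EtOAc) comes back to the route at 10.

Step 2. Proton exchange between the dianion and the acyl donor or product, O-acylation, and premature cyclisation of the diketo-dioxinone during work-up may erode the condensation. The fallback sets out from 1 and replaces the dianion by soft enolisation.
- The lithium dienolate of 1 (LiN(SiMe3)2, THF, −78 °C) is acylated with allyl 3-chloro-3-oxopropanoate to give allyl 4-(2,2-dimethyl-4-oxo-4H-1,3-dioxin-6-yl)-3-oxobutanoate F5.
- MgCl2, pyridine and 2 in CH2Cl2 at 0 °C C-acetylate the carbon between the ketone and the ester, giving allyl 2-acetyl-4-(2,2-dimethyl-4-oxo-4H-1,3-dioxin-6-yl)-3-oxobutanoate F6.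
- Catalytic Pd(PPh3)4 with morpholine in THF removes the allyl group, and the freed acid decarboxylates, coming back to the route at 5.

Further compounds
F1 | step 4 | methyl 4-{[2,4-bis(benzyloxy)-6-methylbenzoyl]oxy}-2-hydroxy-6-methylbenzoate | COC(=O)c1c(C)cc(OC(=O)c2c(C)cc(OCc3ccccc3)cc2OCc2ccccc2)cc1O
F2 | step 3 | 7-hydroxy-2,2,5-trimethyl-4H-1,3-benzodioxin-4-one | Cc1cc(O)cc2OC(C)(C)OC(=O)c12
F3 | step 3 | 7-(benzyloxy)-2,2,5-trimethyl-4H-1,3-benzodioxin-4-one | Cc1cc(OCc3ccccc3)cc2OC(C)(C)OC(=O)c12
F4 | step 3 | methyl 4-{[4-(benzyloxy)-2-hydroxy-6-methylbenzoyl]oxy}-2-hydroxy-6-methylbenzoate | COC(=O)c1c(C)cc(OC(=O)c2c(C)cc(OCc3ccccc3)cc2O)cc1O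
F5 | step 2 | allyl 4-(2,2-dimethyl-4-oxo-4H-1,3-dioxin-6-yl)-3-oxobutanoate | C=CCOC(=O)CC(=O)CC1=CC(=O)OC(C)(C)O1
F6 | step 2 | allyl 2-acetyl-4-(2,2-dimethyl-4-oxo-4H-1,3-dioxin-6-yl)-3-oxobutanoate | C=CCOC(=O)C(C(C)=O)C(=O)CC1=CC(=O)OC(C)(C)O1
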